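Retrosynthesis: the two O–Si bonds are cut first, then ring A at C8–C8a and C4a–C5 (C4a–S and one C5–OMe are the leaving groups). This gives the 5-sulfinyl dihydropyranone 8 and the lavandulyl 1,1-dimethoxy-3-silyloxydiene 18. 8 is cut at C5–S and at C2–C3/O1–C6 (hetero-Diels–Alder); 18 at O–Si, C2–C3 (ketene-acetal acylation) and C4–C5 (malonate alkylation).
Enabling feature: ring A is a 2-alkylphloroglucinol whose three oxygens all differ (C5–OMe, C7–OH, C8a–O1) and which is fused through C4a–C8a to pyranone ring C, whose only stereocentre is C2. The arene can therefore be grown regiospecifically onto the C5=C6 enol-ether bond of a preformed chiral dihydropyranone.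
Forward order: ring B is bought (aldehyde 1), ring C is made by hetero-Diels–Alder, the lavandulyl chain is homologated separately into the diene, ring A is closed last (step 11), and desilylation ends the route.
Stereochemistry: C2 (S) comes from the catalyst-controlled hetero-Diels–Alder; C2'' (R in the target) comes from lipase-resolved (S)-lavandulol, the descriptor changing only through CIP priorities. Ring-A formation creates no lasting stereocentre.
Design choice: a phenylsulfinyl group on C5 activates the electron-rich enol-ether double bond and later leaves as PhSOH by syn-elimination, so no base is needed near the epimerisable C2.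

Key step: step 11

Assumption: the (S,S)-salen–Cr(III) catalyst is taken to direct the diene to the Si face of aldehyde 2, by analogy with simple aryl aldehydes; if the opposite sense is found, its enantiomer is used.
Assumption: the lipase is taken to acetylate (R)-lavandulol faster, so the S alcohol remains; if the preference were reversed, the acetate fraction would be methanolysed to 10.
Abbreviations: TBS = tert-butyldimethylsilyl; lavandulyl = 5-methyl-2-(prop-1-en-2-yl)hex-4-en-1-yl.

Step 1
Reactants: 1 4-hydroxy-2-methoxybenzaldehyde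
Product: 2 4-(TBSO)-2-methoxybenzaldehyde
Conditions: TBSCl, imidazole, DMF, 25 °C
Reagents that add atoms: tert-butyldimethylsilyl chloride, CC(C)(C)[Si](C)(C)Cl
Why: Imidazole-promoted silyl ether formation on the phenol is fast and leaves the aldehyde untouched, and the aryl silyl ether tempers the donor strength of the 4-oxygen for the later acid- and electrophile-exposed steps.

Step 2
Reactants: 2 4-(TBSO)-2-methoxybenzaldehyde; 3 (E)-1-methoxy-3-(trimethylsilyloxy)buta-1,3-diene
Product: 5 (2S)-2-[4-(TBSO)-2-methoxyphenyl]-2,3-dihydro-4H-pyran-4-one, via dihydropyran cycloadduct 4 (not isolated)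
Conditions: (S,S)-(salen)Cr(III)BF4 (3 mol%), 4 Å MS, t-BuOMe, −30 °C; then TFA (cat.), CH2Cl2, 0 °C
Reagents that add atoms: none
Why: Lewis-acid-catalysed asymmetric hetero-Diels–Alder reaction in which the diene attacks the Si face of the catalyst-bound aldehyde, setting C2 as S, after which brief acid treatment eliminates MeOSiMe3 from 4 to unveil the enone.

Step 3
Reactants: 5 (2S)-2-[4-(TBSO)-2-methoxyphenyl]-2,3-dihydro-4H-pyran-4-one
Product: 7 (2S)-2-[4-(TBSO)-2-methoxyphenyl]-5-(phenylsulfanyl)-2,3-dihydro-4H-pyran-4-one, via chloro sulfide adduct 6 (not isolated)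
Conditions: PhSCl, CH2Cl2, −78 °C; then Et3N, −78 → 0 °C
Reagents that add atoms: benzenesulfenyl chloride, ClSc1ccccc1
Why: Electrophilic α-sulfenylation of a vinylogous ester by addition–elimination, in which the sulfenyl chloride adds across the enol-ether double bond (S at nucleophilic C5, Cl at C6) faster than it attacks the silyloxyanisole ring and the amine then removes HCl to restore the enone.

Step 4
Reactants: 7 (2S)-2-[4-(TBSO)-2-methoxyphenyl]-5-(phenylsulfanyl)-2,3-dihydro-4H-pyran-4-one
Product: 8 (2S)-2-[4-(TBSO)-2-methoxyphenyl]-5-(phenylsulfinyl)-2,3-dihydro-4H-pyran-4-one (both epimers at sulfur)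
Conditions: mCPBA (1.0 equiv), NaHCO3, CH2Cl2, −78 → −40 °C
Reagents that add atoms: 3-chloroperoxybenzoic acid, OOC(=O)c1cccc(Cl)c1
Why: Sulfide-to-sulfoxide oxidation with one equivalent of peracid at low temperature outpaces attack on the deactivated enone double bond or the arene, and the uncontrolled sulfur stereocentre is irrelevant because sulfur is expelled in step 11.

Step 5
Reactants: 9 (±)-lavandulol
Product: 10 (S)-lavandulol
Conditions: immobilised Candida antarctica lipase B, vinyl acetate, hexane, 25 °C, stopped at ca. 65% conversion; chromatography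
Reagents that add atoms: none
Why: Lipase-catalysed kinetic resolution (enantioselective transesterification with an irreversible acyl donor) in which the R alcohol is acetylated faster, so running past half conversion should leave the S alcohol, the source of C2'', in high enantiomeric purity.

Step 6
Reactants: 10 (S)-lavandulol
Product: 11 (3S)-3-(iodomethyl)-2,6-dimethylhepta-1,5-diene
Conditions: PPh3, I2, imidazole, CH2Cl2, 0 → 25 °C
Reagents that add atoms: iodine, II
Why: Appel-type iodination replaces the primary hydroxyl by SN2 at CH2, which touches neither the adjacent stereocentre nor the two alkenes.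

Step 7
Reactants: 11 (3S)-3-(iodomethyl)-2,6-dimethylhepta-1,5-diene
Product: 12 dimethyl 2-[(2R)-lavandulyl]propanedioate
Conditions: dimethyl malonate (2 equiv), NaH, THF/DMF, 0 → 65 °C
Reagents that add atoms: dimethyl malonate, COC(=O)CC(=O)OC
Why: Malonic ester alkylation, in which the soft, weakly basic malonate anion displaces the primary iodide by SN2 with little E2 despite β-branching and without involving the stereocentre.

Step 8
Reactants: 12 dimethyl 2-[(2R)-lavandulyl]propanedioate
Product: 14 (4S)-7-methyl-4-(prop-1-en-2-yl)oct-6-enoic acid, via malonic acid 13 (not isolated)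
Conditions: LiOH, THF/MeOH/H2O, 50 °C; 1 M HCl, 0 °C; then pyridine, 110 °C
Reagents that add atoms: lithium hydroxide, [Li+].[OH-]
Why: Saponification followed by thermal decarboxylation of the malonic acid (malonic ester synthesis) in pyridine, a buffered medium that spares the acid-sensitive isopropenyl and prenyl alkenes.

Step 9
Reactants: 14 (4S)-7-methyl-4-(prop-1-en-2-yl)oct-6-enoic acid; 15 ketene dimethyl acetal (1,1-dimethoxyethene)
Product: 17 (6S)-1,1-dimethoxy-9-methyl-6-(prop-1-en-2-yl)deca-1,8-dien-3-one, via acid chloride 16 (not isolated)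
Conditions: 1-chloro-N,N,2-trimethylpropenylamine, CH2Cl2, 0 → 25 °C; then 15 (2.5 equiv), Et2O, 0 → 25 °C
Reagents that add atoms: none
Why: Neutral acid chloride formation followed by C-acylation of the ketene acetal, whose second equivalent scavenges HCl as methyl acetate and chloromethane, is the classical route to β-keto ketene acetals and avoids amine-induced ketene formation.

Step 10
Reactants: 17 (6S)-1,1-dimethoxy-9-methyl-6-(prop-1-en-2-yl)deca-1,8-dien-3-one
Product: 18 (3Z,6R)-3-(TBSO)-1,1-dimethoxy-9-methyl-6-(prop-1-en-2-yl)deca-1,3,8-triene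
Conditions: TBSOTf, Et3N, Et2O, −78 → 0 °C; used crude after filtration under argon
Reagents that add atoms: tert-butyldimethylsilyl trifluoromethanesulfonate, CC(C)(C)[Si](C)(C)OS(=O)(=O)C(F)(F)F
Why: Soft enolisation and O-silylation of the vinylogous carbonyl can only deprotonate at C4, the sole enolisable position, and the Z silyl dienol ether (chain trans to C2 across C3=C4, as an s-cis diene requires) should predominate for steric reasons.

Step 11
Reactants: 8 (2S)-2-[4-(TBSO)-2-methoxyphenyl]-5-(phenylsulfinyl)-2,3-dihydro-4H-pyran-4-one; 18 (3Z,6R)-3-(TBSO)-1,1-dimethoxy-9-methyl-6-(prop-1-en-2-yl)deca-1,3,8-triene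
Product: 21 7,4'-bis-O-TBS-(2S)-2'-methoxykurarinone, via sulfinyl cycloadduct 19 (not isolated), via dimethoxy dihydroarene 20 (not isolated)
Conditions: 18 (2.5 equiv), PhMe, 4 Å MS, 25 → 70 °C; then SiO2, CH2Cl2, 25 °C
Reagents that add atoms: none
Why: Proposed new method: the sulfinyl and keto groups on C5 of 8 make C6 the electrophilic end of the enol-ether double bond, so the nucleophilic C4 of diene 18 should bond to C6 (future C8–C8a) and the ketene-acetal carbon C1 to C5 (future C5–C4a) in an asynchronous, normal-demand [4+2] cycloaddition; ring A is thus closed by intermolecular cycloaddition onto the C5=C6 bond of ring C, giving the cis-fused adduct 19. In 19 the sulfinyl group on C4a and the hydrogen on C8a are cis, so thermal syn-elimination of benzenesulfenic acid restores the C4a=C8a double bond (20), and 1,4-loss of methanol across C5/C8 then aromatises the ring. The closest known reaction types are the cycloaddition–aromatisation of 1,1-dialkoxy-3-silyloxydienes with haloquinones and the cycloaddition–sulfoxide elimination of sulfinylquinones and 3-sulfinylchromones; a monocyclic 2,3-dihydropyran-4-one has not been used in this way. No lasting stereocentre is formed: the transient centres at C4a, C8 and C8a are erased on aromatisation, while C2 and C2'' are remote spectators under these base- and acid-free conditions. The selectivity required is regiochemical (OMe at C5, OSi at C7, chain at C8), secured by the polarity match just described, and periselective ([4+2] on the diene rather than hetero-Diels–Alder on the enone), secured by the s-trans enone geometry that the six-membered ring enforces.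

Step 12
Reactants: 21 7,4'-bis-O-TBS-(2S)-2'-methoxykurarinone
Product: 22 (2S)-2'-methoxykurarinone
Conditions: HF·pyridine, pyridine, THF, 0 → 25 °C
Reagents that add atoms: none
Why: Fluoride-mediated cleavage of both aryl silyl ethers in a pyridine-buffered medium avoids both base-induced ring opening at C2 (flavanone–chalcone equilibration) and acid-induced cyclisation of the 7-hydroxyl onto the isopropenyl group.

Compound list
1 | 4-hydroxy-2-methoxybenzaldehyde | COc1cc(O)ccc1C=O | starting material
2 | 4-(TBSO)-2-methoxybenzaldehyde | COc1cc(O[Si](C)(C)C(C)(C)C)ccc1C=O | intermediate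
3 | (E)-1-methoxy-3-(trimethylsilyloxy)buta-1,3-diene | CO/C=C/C(=C)O[Si](C)(C)C | starting material
4 | (6S)-6-[4-(TBSO)-2-methoxyphenyl]-2-methoxy-4-(trimethylsilyloxy)-5,6-dihydro-2H-pyran, both C2 epimers | COC1C=C(O[Si](C)(C)C)C[C@@H](c2ccc(O[Si](C)(C)C(C)(C)C)cc2OC)O1 | intermediate (not isolated)
5 | (2S)-2-[4-(TBSO)-2-methoxyphenyl]-2,3-dihydro-4H-pyran-4-one | O=C1C=CO[C@H](c2ccc(O[Si](C)(C)C(C)(C)C)cc2OC)C1 | intermediate
6 | (2S)-6-chloro-2-[4-(TBSO)-2-methoxyphenyl]-5-(phenylsulfanyl)oxan-4-one, 5,6-trans adduct, configuration at C5/C6 not controlled | O=C1C(Sc2ccccc2)C(Cl)O[C@H](c2ccc(O[Si](C)(C)C(C)(C)C)cc2OC)C1 | intermediate (not isolated)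
7 | (2S)-2-[4-(TBSO)-2-methoxyphenyl]-5-(phenylsulfanyl)-2,3-dihydro-4H-pyran-4-one | O=C1C(Sc2ccccc2)=CO[C@H](c2ccc(O[Si](C)(C)C(C)(C)C)cc2OC)C1 | intermediate
8 | (2S)-2-[4-(TBSO)-2-methoxyphenyl]-5-(phenylsulfinyl)-2,3-dihydro-4H-pyran-4-one, both epimers at sulfur | O=C1C(S(=O)c2ccccc2)=CO[C@H](c2ccc(O[Si](C)(C)C(C)(C)C)cc2OC)C1 | intermediate (key-step precursor)
9 | (±)-lavandulol, 5-methyl-2-(prop-1-en-2-yl)hex-4-en-1-ol | C=C(C)C(CC=C(C)C)CO | starting material
10 | (S)-lavandulol, (2S)-5-methyl-2-(prop-1-en-2-yl)hex-4-en-1-ol | C=C(C)[C@H](CC=C(C)C)CO | intermediate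
11 | (3S)-3-(iodomethyl)-2,6-dimethylhepta-1,5-diene | C=C(C)[C@H](CC=C(C)C)CI | intermediate
12 | dimethyl 2-[(2R)-5-methyl-2-(prop-1-en-2-yl)hex-4-en-1-yl]propanedioate | C=C(C)[C@H](CC=C(C)C)CC(C(=O)OC)C(=O)OC | intermediate
13 | 2-[(2R)-5-methyl-2-(prop-1-en-2-yl)hex-4-en-1-yl]propanedioic acid | C=C(C)[C@H](CC=C(C)C)CC(C(=O)O)C(=O)O | intermediate (not isolated)
14 | (4S)-7-methyl-4-(prop-1-en-2-yl)oct-6-enoic acid | C=C(C)[C@H](CC=C(C)C)CCC(=O)O | intermediate
15 | ketene dimethyl acetal, 1,1-dimethoxyethene | C=C(OC)OC | starting material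
16 | (4S)-7-methyl-4-(prop-1-en-2-yl)oct-6-enoyl chloride | C=C(C)[C@H](CC=C(C)C)CCC(=O)Cl | intermediate (not isolated)
17 | (6S)-1,1-dimethoxy-9-methyl-6-(prop-1-en-2-yl)deca-1,8-dien-3-one | C=C(C)[C@H](CC=C(C)C)CCC(=O)C=C(OC)OC | intermediate
18 | (3Z,6R)-3-(TBSO)-1,1-dimethoxy-9-methyl-6-(prop-1-en-2-yl)deca-1,3,8-triene | C=C(C)[C@H](CC=C(C)C)C/C=C(\O[Si](C)(C)C(C)(C)C)C=C(OC)OC | intermediate (key-step precursor)
19 | (2S)-2-[4-(TBSO)-2-methoxyphenyl]-7-(TBSO)-5,5-dimethoxy-8-[(2R)-lavandulyl]-4a-(phenylsulfinyl)-2,3,4a,5,8,8a-hexahydro-4H-chromen-4-one, cis-fused, mixture at C4a/C8/C8a and sulfur | C=C(C)[C@H](CC=C(C)C)CC1C(O[Si](C)(C)C(C)(C)C)=CC(OC)(OC)C2(S(=O)c3ccccc3)C(=O)C[C@@H](c3ccc(O[Si](C)(C)C(C)(C)C)cc3OC)OC12 | intermediate (not isolated)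
20 | (2S)-2-[4-(TBSO)-2-methoxyphenyl]-7-(TBSO)-5,5-dimethoxy-8-[(2R)-lavandulyl]-2,3,5,8-tetrahydro-4H-chromen-4-one, both C8 epimers | C=C(C)[C@H](CC=C(C)C)CC1C(O[Si](C)(C)C(C)(C)C)=CC(OC)(OC)C2=C1O[C@H](c1ccc(O[Si](C)(C)C(C)(C)C)cc1OC)CC2=O | intermediate (not isolated)
21 | 7,4'-bis-O-TBS-(2S)-2'-methoxykurarinone, (2S)-7-(TBSO)-2-[4-(TBSO)-2-methoxyphenyl]-5-methoxy-8-[(2R)-lavandulyl]chroman-4-one | C=C(C)[C@H](CC=C(C)C)Cc1c(O[Si](C)(C)C(C)(C)C)cc(OC)c2c1O[C@H](c1ccc(O[Si](C)(C)C(C)(C)C)cc1OC)CC2=O | intermediate (key-step product)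
22 | (2S)-2'-methoxykurarinone | C=C(C)[C@H](CC=C(C)C)Cc1c(O)cc(OC)c2c1O[C@H](c1ccc(O)cc1OC)CC2=O | target

Total step count: 12. Longest linear sequence: 8 steps (steps 5–12, from (±)-lavandulol).

Steps most likely to fail

Step 11 (proposed new method). The reaction may stop after the first C–C bond, through vinylogous Michael addition and silyl transfer without ring closure, or the diene may be hydrolysed or consumed by the liberated sulfenic acid before it cycloadds. The fallback abandons the arene-last order and uses only known reactions, setting out from iodide 11 and returning at 21. 5-Methoxyresorcinol is protected (MOMCl, iPr2NEt) as 1-methoxy-3,5-bis(methoxymethoxy)benzene F1. Lithiation between the two MOM ethers (n-BuLi, THF, 0 °C) and alkylation with 11 (DMPU) gives the 2-lavandulyl arene F2. A second ortho-lithiation (n-BuLi, TMEDA), now between OMOM and OMe, and acylation with (E)-N,3-dimethoxy-N-methylacrylamide gives the aryl β-methoxyvinyl ketone F3. Methanolic HCl at 25 °C removes both MOM groups and closes the pyranone to 7-hydroxy-8-lavandulyl-5-methoxychromone F4, which is silylated (TBSCl, imidazole) to the 7-silyloxychromone F5. Separately, 4-bromo-3-methoxyphenol is silylated to the aryl bromide silyl ether F6 and converted (n-BuLi, B(OiPr)3, aqueous work-up) into the arylboronic acid F7. Rhodium(I)/chiral diene-catalysed asymmetric 1,4-addition of F7 to chromone F5 sets C2 as S and gives 21 directly.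

Step 2. Facial discrimination and turnover may be poor with the electron-rich, ortho-substituted aldehyde, and the acid treatment may ionise the benzylic C2–O bond and erode the enantiomeric purity. The fallback replaces the cycloaddition by a reagent-controlled aldol route, setting out from 2 and returning at 5. The boron enolate of (E)-4-methoxybut-3-en-2-one (Ipc2BCl, iPr2NEt, Et2O, −78 °C; the reagent enantiomer is chosen to give the S carbinol) adds to 2 to give the β-hydroxy enone (1E,5S)-5-[4-(TBSO)-2-methoxyphenyl]-5-hydroxy-1-methoxypent-1-en-3-one F8. PPTS in CH2Cl2 then closes the ring by oxa-Michael addition and loss of methanol to give 5.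

Step 5. The lipase may discriminate too weakly between the enantiomers of a primary alcohol whose stereocentre is β to oxygen, so the recovered alcohol stays enantiomerically impure at acceptable conversion. The fallback resolves through covalent diastereomers, setting out from 9 and returning at 10. Esterification of 9 with (S)-naproxen (DCC, DMAP, CH2Cl2) gives (S)-lavandulyl (S)-naproxenate F9 together with its diastereomer (R)-lavandulyl (S)-naproxenate F10. The two are separated by chromatography or crystallisation, and saponification of F9 (LiOH, THF/MeOH/H2O) releases 10.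

Further compounds
F1 | step 11 | 1-methoxy-3,5-bis(methoxymethoxy)benzene | COCOc1cc(OC)cc(OCOC)c1
F2 | step 11 | 5-methoxy-1,3-bis(methoxymethoxy)-2-[(2R)-5-methyl-2-(prop-1-en-2-yl)hex-4-en-1-yl]benzene | C=C(C)[C@H](CC=C(C)C)Cc1c(OCOC)cc(OC)cc1OCOC
F3 | step 11 | (E)-3-methoxy-1-{6-methoxy-2,4-bis(methoxymethoxy)-3-[(2R)-5-methyl-2-(prop-1-en-2-yl)hex-4-en-1-yl]phenyl}prop-2-en-1-one | C=C(C)[C@H](CC=C(C)C)Cc1c(OCOC)cc(OC)c(C(=O)/C=C/OC)c1OCOC
F4 | step 11 | 7-hydroxy-5-methoxy-8-[(2R)-5-methyl-2-(prop-1-en-2-yl)hex-4-en-1-yl]-4H-chromen-4-one | C=C(C)[C@H](CC=C(C)C)Cc1c(O)cc(OC)c2c1OC=CC2=O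
F5 | step 11 | 7-(TBSO)-5-methoxy-8-[(2R)-5-methyl-2-(prop-1-en-2-yl)hex-4-en-1-yl]-4H-chromen-4-one | C=C(C)[C@H](CC=C(C)C)Cc1c(O[Si](C)(C)C(C)(C)C)cc(OC)c2c1OC=CC2=O
F6 | step 11 | (4-bromo-3-methoxyphenoxy)(tert-butyl)dimethylsilane | COc1cc(O[Si](C)(C)C(C)(C)C)ccc1Br
F7 | step 11 | [4-(TBSO)-2-methoxyphenyl]boronic acid | COc1cc(O[Si](C)(C)C(C)(C)C)ccc1B(O)O
F8 | step 2 | (1E,5S)-5-[4-(TBSO)-2-methoxyphenyl]-5-hydroxy-1-methoxypent-1-en-3-one | CO/C=C/C(=O)C[C@H](O)c1ccc(O[Si](C)(C)C(C)(C)C)cc1OC
F9 | step 5 | (S)-lavandulyl (S)-2-(6-methoxynaphthalen-2-yl)propanoate | C=C(C)[C@H](CC=C(C)C)COC(=O)[C@@H](C)c1ccc2cc(OC)ccc2c1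
F10 | step 5 | (R)-lavandulyl (S)-2-(6-methoxynaphthalen-2-yl)propanoate | C=C(C)[C@@H](CC=C(C)C)COC(=O)[C@@H](C)c1ccc2cc(OC)ccc2c1
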